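The earlier runs and the new flask stem from a simulated flask for substances that don't exist.

At the last reading of each earlier run, 60.0 min, the feed has just ended, so what is missing from the charge has reacted and must stand as target or self-condensation product.

in all of them: free catalyst 0.1 mol%
- Friday's: starting material 0.28 M (fed, over 1.0 h); coupling partner 0.70 equiv; run made earlier; the fed solution adds 0.20 times the starting volume
- Thursday's: starting material 0.44 M (fed, over 1.0 h); coupling partner 0.70 equiv; run made earlier; the fed solution adds 0.20 times the starting volume
- Sunday's: starting material 0.20 M (fed, over 1.0 h); coupling partner 1.4 equiv; run made earlier; the fed solution adds 0.20 times the starting volume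
- flask: starting material 0.20 M (fed, over 1.0 h); coupling partner 0.700 equiv; the fed solution adds 0.20 times the starting volume; time 1.0 h

- Friday's (time / min: starting material / %, target / %): 15.0: 24.0, 0.5; 30.0: 44.2, 2.3; 50.0: 64.8, 6.3; 60.0: 73.2, 7.1
- Thursday's (time / min: starting material / %, target / %): 8.00: 13.1, 0.1; 20.0: 29.2, 1.7; 40.0: 51.2, 6.3; 60.0: 64.4, 11.3
- Sunday's (time / min: starting material / %, target / %): 8.00: 12.8, 0.5; 20.0: 31.4, 0.8; 40.0: 58.0, 2.3; 60.0: 79.1, 6.8

(each reading ± 0.5 percentage points)

- part of the starting material that has reacted at 1.0 h
- share of free coupling partner in free coupling partner and idle adduct together, at 1.0 h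

Pooled over these runs, 69.7% of what had reacted had gone to self-condensation product; that part is the condensation share, a selectivity read from the last readings. Singly it reads 68.3% on Thursday, 73.5% on Friday and 67.5% on Sunday.

Two chemists expect this flask, with Sunday's charge of starting material, to lose about Sunday's 14.1% to self-condensation, and they part over the target. The first says target follows the coupling partner in proportion. This flask has 0.700 equiv against Sunday's 1.4 equiv, so it makes half of Sunday's 6.8% and reacts 17.5%, which implies a share of 80.6%. But that stands above the shares read, though those runs differ in starting material as well as in equivalents, so this counts against the proportion without disproving it.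

The second chemist made the forecast, on the ground that “Self-condensation scales with concentration”, with target near 5 %: 19.4% reacted, and 96% for the free share, the binding there being a guess.

The flask gives 21.0% reacted and a free share of 96.6%, so the forecast held.

    starting material + free catalyst → catalyst intermediate A (k = 0.299 M⁻¹ s⁻¹)
    coupling partner + catalyst intermediate A ⇌ catalyst intermediate B (K = 6.30 M⁻¹, k = 3.08 M⁻¹ s⁻¹)
    catalyst intermediate B → released group + catalyst intermediate C (k = 0.735 s⁻¹)
    catalyst intermediate C → free catalyst + target (k = 4.10 s⁻¹)
    coupling partner + released group ⇌ idle adduct, settled at all times (K = 4.80 M⁻¹)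
    2 starting material → self-condensation product (k = 4.72 × 10⁻⁴ M⁻¹ s⁻¹)
    coupling partner + catalyst intermediate B ⇌ idle complex, settled at all times (K = 18.0 M⁻¹)

Up to 1.00 h the flask built up starting material to 79.0% of the charge, and the entry step reached the midpoint of its turnover at 0.654 h. At 1.00 h self-condensation product stood at 14.4% and target at 6.58%, while the condensation share of the reacted 21.0% makes 14.6%. That target in this flask stood above the first chemist's 3.40%, and at the same time this flask held more free catalyst, 73.0%, than catalyst intermediate A, 15.2%. A neighbour flask, the same but with 0.34 M of starting material, reacted 30.1%, of which the condensation share makes 21.0%, and it held 20.7% self-condensation product.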